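**Plan**
- Retrosynthetic cuts, in order: the benzyl ether on the 7-hydroxyl of the lower chromone; C8–O (epoxide opening) and C7–O (epoxidation of a C7=C8 alkene); then C4a–C5 and C6–C7 together (Diels–Alder reaction with loss of CO2); last, the enol C–O bonds of the dienophile and the pyrone and pyranone rings of the diene.
- Enabling feature: C4a=C8a of ring A (the 4-pyranone) and C8–C7 of ring B (the carbocycle) become the diene of a 2-pyrone once C4a and C7 are tied by a –C(=O)–O– bridge, as in 2-(2-phenylethyl)pyrano[4,3-b]pyran-4,5-dione 16. The bridge is not in the target and leaves as CO2, which returns the C4a=C8a bond to ring A.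
- Forward order: lower chromone by Claisen condensation and cyclodehydration, then the E-aryloxyvinyl acetate 8 by two copper-catalysed C–O couplings. Ring A by acylketene–enamine annulation, the pyrone ring by amide-acetal condensation and lactonisation. Ring B by cycloaddition of 16 with 8, which also joins the two halves through the C5–O–aryl ether; then deacetylation, epoxidation, hydrolysis and debenzylation.
- Stereochemistry: C5/C6 trans from the E alkene (suprafacial addition), absolute sense from a chiral Yb–BINOL Lewis acid. C7 from hydroxyl-directed epoxidation syn to the C6 hydroxyl; C8 from inversion in the epoxide opening.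

Key step: step 8

Remark (assumption): the catalyst made from (R)-BINOL is taken to give the (5S,6S) series in step 8; if a first run shows the opposite sense, (S)-BINOL is used and nothing else changes.
Remark (assumption): 6 and 12 are taken as commercial. Chromone numbering (O1, C2 to C8a) is used for both halves; ring A is the 4-pyranone and ring B the carbocycle of the upper half.

**Step 1**
Reactants: 1 1-(2,4,5-trihydroxyphenyl)ethan-1-one
Product: 2 1-[4-(benzyloxy)-2,5-dihydroxyphenyl]ethan-1-one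
Conditions: BnBr (1.05 equiv), NaHCO3 (1.2 equiv), NaI (0.1 equiv), DMF, 40 °C
Reagents that add atoms: benzyl bromide, BrCc1ccccc1
Why: Williamson etherification, in which the 4-hydroxyl (para to the acetyl group) is the most acidic phenol and the only one ionised by NaHCO3, while the 2-hydroxyl is held in a hydrogen bond to the ketone, so mono-benzylation at O4 is expected.

**Step 2**
Reactants: 2 1-[4-(benzyloxy)-2,5-dihydroxyphenyl]ethan-1-one; 3 ethyl 3-phenylpropanoate
Product: 5 7-(benzyloxy)-6-hydroxy-2-(2-phenylethyl)-4H-chromen-4-one, via diketone 4 (not isolated)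
Conditions: LiN(SiMe3)2 (4.2 equiv), THF, −78 °C to rt; aq. HCl work-up; crude 4 with p-TsOH·H2O (0.1 equiv), toluene, 80 °C
Reagents that add atoms: none
Why: Claisen condensation of the ketone enolate (formed after both phenols are deprotonated) with the ester gives the 1,3-diketone, and acid-catalysed cyclodehydration through the 2-hydroxyl closes the 4-pyranone, the standard chromone synthesis.

**Step 3**
Reactants: 5 7-(benzyloxy)-6-hydroxy-2-(2-phenylethyl)-4H-chromen-4-one; 6 (E)-1,2-bis(4,4,5,5-tetramethyl-1,3,2-dioxaborolan-2-yl)ethene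
Product: 7 7-(benzyloxy)-2-(2-phenylethyl)-6-{[(E)-2-(4,4,5,5-tetramethyl-1,3,2-dioxaborolan-2-yl)ethenyl]oxy}-4H-chromen-4-one
Conditions: 6 (3 equiv), Cu(OAc)2 (0.2 equiv), pyridine (2 equiv), 4 Å MS, O2 (1 atm), CH2Cl2, rt
Reagents that add atoms: none
Why: Chan–Lam oxidative C–O coupling of the only free phenol with one alkenyl–boron bond should proceed with retention of the E geometry, and the excess of 6 suppresses double coupling.

**Step 4**
Reactants: 7 7-(benzyloxy)-2-(2-phenylethyl)-6-{[(E)-2-(4,4,5,5-tetramethyl-1,3,2-dioxaborolan-2-yl)ethenyl]oxy}-4H-chromen-4-one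
Product: 8 (E)-2-{[7-(benzyloxy)-4-oxo-2-(2-phenylethyl)-4H-chromen-6-yl]oxy}ethenyl acetate
Conditions: AcOH (3 equiv), Cu(OAc)2 (0.2 equiv), DMAP (0.4 equiv), 4 Å MS, O2 (1 atm), MeCN, 40 °C
Reagents that add atoms: acetic acid, CC(=O)O
Why: Chan–Lam-type copper-catalysed oxidative coupling of a carboxylic acid with an alkenylboronate, again with retention, should give the E enol acetate whose geometry later fixes the trans relation of C5 and C6.

**Step 5**
Reactants: 9 2,2-dimethyl-1,3-dioxane-4,6-dione (Meldrum's acid); 10 3-phenylpropanoyl chloride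
Product: 11 5-(1-hydroxy-3-phenylpropylidene)-2,2-dimethyl-1,3-dioxane-4,6-dione
Conditions: pyridine (2.2 equiv), CH2Cl2, 0 °C to rt
Reagents that add atoms: none
Why: C-acylation of Meldrum's acid by an acid chloride, the standard route to acyl Meldrum's acids.

**Step 6**
Reactants: 11 5-(1-hydroxy-3-phenylpropylidene)-2,2-dimethyl-1,3-dioxane-4,6-dione; 12 ethyl (E)-3-(pyrrolidin-1-yl)but-2-enoate
Product: 14 ethyl 2-methyl-4-oxo-6-(2-phenylethyl)-4H-pyran-3-carboxylate, via acylketene 13 (not isolated)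
Conditions: toluene, 110 °C, slow addition of 11 (1.5 equiv) to 12
Reagents that add atoms: none
Why: Thermal retro-[4+2] of the acyl Meldrum's acid releases the acylketene, which undergoes formal [4+2] cycloaddition with the nucleophilic enamine carbon and then loses pyrrolidine to give the 4-pyranone (acylketene–enamine pyranone synthesis).

**Step 7**
Reactants: 14 ethyl 2-methyl-4-oxo-6-(2-phenylethyl)-4H-pyran-3-carboxylate
Product: 16 2-(2-phenylethyl)-4H,5H-pyrano[4,3-b]pyran-4,5-dione, via enamine 15 (not isolated)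
Conditions: Me2NCH(OMe)2 (2 equiv), toluene, 90 °C; evaporate; AcOH/H2O (4:1), 60 °C
Reagents that add atoms: N,N-dimethylformamide dimethyl acetal, COC(OC)N(C)C; water, O
Why: The 2-methyl group, vinylogous to both the ketone and the ester, condenses with the amide acetal in preference to the less acidic and more hindered phenylethyl methylene, and acid hydrolysis of the enamine with lactonisation onto the neighbouring ester closes the 2-pyrone, as in the isocoumarin synthesis from 2-methylbenzoates.

**Step 8**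
Reactants: 16 2-(2-phenylethyl)-4H,5H-pyrano[4,3-b]pyran-4,5-dione; 8 (E)-2-{[7-(benzyloxy)-4-oxo-2-(2-phenylethyl)-4H-chromen-6-yl]oxy}ethenyl acetate
Product: 18 (5S,6S)-5-{[7-(benzyloxy)-4-oxo-2-(2-phenylethyl)-4H-chromen-6-yl]oxy}-4-oxo-2-(2-phenylethyl)-5,6-dihydro-4H-chromen-6-yl acetate, via bridged lactone 17 (not isolated)
Conditions: Yb(OTf)3 (0.1 equiv), (R)-BINOL (0.12 equiv), i-Pr2NEt (0.25 equiv), 4 Å MS, CH2Cl2, 0 °C to rt; then Et3N (0.3 equiv), toluene, 80 °C
Reagents that add atoms: none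
Why: The Yb–BINOL complex should chelate the C4 ketone and the lactone carbonyl of 16 (both on C4a) and lower the LUMO of the pyrone diene C4a=C8a–C8=C7, so that the acetoxy-bearing carbon of 8 (β to the stronger aryloxy donor) attacks the δ-position C7 and the aryloxy-stabilised carbon closes onto C4a in an asynchronous inverse-electron-demand Diels–Alder reaction; on warming, the bridged lactone 17 loses CO2 by retro-[4+2], which removes the temporary –C(=O)–O– bridge and returns the C4a=C8a bond to ring A. The closest known reaction type is the Lewis-acid-catalysed inverse-demand Diels–Alder reaction of 3-carbonyl-2-pyrones with enol ethers followed by thermal CO2 extrusion. Ring B is closed by this intermolecular [4+2] cycloaddition, suprafacial on both partners, and survives the cycloreversion as a cyclohexadiene. C5 and C6 come out trans because the E geometry of 8 is transferred stereospecifically, and their absolute configuration (5S,6S) is set by the chiral ytterbium complex, which blocks one face of the chelated diene, together with the endo preference of the aryloxy group. The step needs regioselectivity (secured by the donor order aryloxy > acetoxy and by C7 being the unsubstituted, doubly vinylogous acceptor carbon), endo/exo fidelity (the two topicities lead to opposite enantiomers after CO2 loss) and survival of the dihydroarene, which is helped by the trans arrangement (neither leaving group has an anti-periplanar hydrogen) and by quenching the Lewis acid with Et3N before heating.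

**Step 9**
Reactants: 18 (5S,6S)-5-{[7-(benzyloxy)-4-oxo-2-(2-phenylethyl)-4H-chromen-6-yl]oxy}-4-oxo-2-(2-phenylethyl)-5,6-dihydro-4H-chromen-6-yl acetate
Product: 19 (5S,6S)-5-{[7-(benzyloxy)-4-oxo-2-(2-phenylethyl)-4H-chromen-6-yl]oxy}-6-hydroxy-2-(2-phenylethyl)-5,6-dihydro-4H-chromen-4-one
Conditions: K2CO3 (0.2 equiv), MeOH, −10 °C; AcOH quench
Reagents that add atoms: none
Why: Base-catalysed transesterification (methanolysis) of the secondary acetate at low temperature should leave C5 and C6 untouched, since the trans arrangement offers no anti-periplanar hydrogen for elimination of the aryloxide.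

**Step 10**
Reactants: 19 (5S,6S)-5-{[7-(benzyloxy)-4-oxo-2-(2-phenylethyl)-4H-chromen-6-yl]oxy}-6-hydroxy-2-(2-phenylethyl)-5,6-dihydro-4H-chromen-4-one
Product: 20 (5S,6R,7R,8R)-5-{[7-(benzyloxy)-4-oxo-2-(2-phenylethyl)-4H-chromen-6-yl]oxy}-7,8-epoxy-6-hydroxy-2-(2-phenylethyl)-5,6,7,8-tetrahydro-4H-chromen-4-one (epoxide cis to the 6-hydroxyl, trans to the 5-aryloxy group)
Conditions: mCPBA (1.5 equiv), CH2Cl2, 0 °C to rt
Reagents that add atoms: 3-chloroperoxybenzoic acid, O=C(OO)c1cccc(Cl)c1
Why: Hydroxyl-directed peracid epoxidation (Prilezhaev reaction) of the C7=C8 alkene should deliver oxygen to the face syn to the allylic C6 hydroxyl, which is also the face opposite to the C5 aryloxy group, setting C7 and C8, while the pyranone double bonds are too electron-poor to react.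

**Step 11**
Reactants: 20 (5S,6R,7R,8R)-5-{[7-(benzyloxy)-4-oxo-2-(2-phenylethyl)-4H-chromen-6-yl]oxy}-7,8-epoxy-6-hydroxy-2-(2-phenylethyl)-5,6,7,8-tetrahydro-4H-chromen-4-one
Product: 21 (5S,6S,7R,8S)-5-{[7-(benzyloxy)-4-oxo-2-(2-phenylethyl)-4H-chromen-6-yl]oxy}-6,7,8-trihydroxy-2-(2-phenylethyl)-5,6,7,8-tetrahydro-4H-chromen-4-one
Conditions: HClO4 (0.1 equiv), THF/H2O (3:1), 0 °C to rt
Reagents that add atoms: water, O
Why: Acid-catalysed epoxide hydrolysis by SN2-type trans-diaxial attack of water at C8, the allylic carbon distal to the C6 hydroxyl (attack at C7 is retarded inductively by the neighbouring carbinol), should invert C8 and keep the C7–O bond, giving the 6,7-cis, 7,8-trans triol.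

**Step 12**
Reactants: 21 (5S,6S,7R,8S)-5-{[7-(benzyloxy)-4-oxo-2-(2-phenylethyl)-4H-chromen-6-yl]oxy}-6,7,8-trihydroxy-2-(2-phenylethyl)-5,6,7,8-tetrahydro-4H-chromen-4-one
Product: 22 (5S,6S,7R,8S)-6,7,8-trihydroxy-5-{[7-hydroxy-4-oxo-2-(2-phenylethyl)-4H-chromen-6-yl]oxy}-2-(2-phenylethyl)-5,6,7,8-tetrahydro-4H-chromen-4-one
Conditions: H2 (1 atm), Pd/C (10 %), EtOAc/MeOH, rt
Reagents that add atoms: none
Why: Hydrogenolysis of the aryl benzyl ether over palladium under mild conditions, which the chromone double bonds and the secondary aryl alkyl ether at C5 should survive, affects no stereocentre.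

**Compound list**
1 | 1-(2,4,5-trihydroxyphenyl)ethan-1-one | CC(=O)c1cc(O)c(O)cc1O | starting material
2 | 1-[4-(benzyloxy)-2,5-dihydroxyphenyl]ethan-1-one | CC(=O)c1cc(O)c(OCc2ccccc2)cc1O | intermediate
3 | ethyl 3-phenylpropanoate | CCOC(=O)CCc1ccccc1 | starting material
4 | 1-[4-(benzyloxy)-2,5-dihydroxyphenyl]-5-phenylpentane-1,3-dione (diketone, formed in the flask) | O=C(CC(=O)CCc1ccccc1)c1cc(O)c(OCc2ccccc2)cc1O | intermediate
5 | 7-(benzyloxy)-6-hydroxy-2-(2-phenylethyl)-4H-chromen-4-one | O=c1cc(CCc2ccccc2)oc2cc(OCc3ccccc3)c(O)cc12 | intermediate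
6 | (E)-1,2-bis(4,4,5,5-tetramethyl-1,3,2-dioxaborolan-2-yl)ethene | CC1(C)OB(/C=C/B2OC(C)(C)C(C)(C)O2)OC1(C)C | starting material
7 | 7-(benzyloxy)-2-(2-phenylethyl)-6-{[(E)-2-(4,4,5,5-tetramethyl-1,3,2-dioxaborolan-2-yl)ethenyl]oxy}-4H-chromen-4-one | CC1(C)OB(/C=C/Oc2cc3c(=O)cc(CCc4ccccc4)oc3cc2OCc2ccccc2)OC1(C)C | intermediate
8 | (E)-2-{[7-(benzyloxy)-4-oxo-2-(2-phenylethyl)-4H-chromen-6-yl]oxy}ethenyl acetate | CC(=O)O/C=C/Oc1cc2c(=O)cc(CCc3ccccc3)oc2cc1OCc1ccccc1 | intermediate
9 | 2,2-dimethyl-1,3-dioxane-4,6-dione (Meldrum's acid) | CC1(C)OC(=O)CC(=O)O1 | starting material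
10 | 3-phenylpropanoyl chloride | O=C(Cl)CCc1ccccc1 | starting material
11 | 5-(1-hydroxy-3-phenylpropylidene)-2,2-dimethyl-1,3-dioxane-4,6-dione | CC1(C)OC(=O)C(=C(O)CCc2ccccc2)C(=O)O1 | intermediate
12 | ethyl (E)-3-(pyrrolidin-1-yl)but-2-enoate | CCOC(=O)/C=C(\C)N1CCCC1 | starting material
13 | 3-oxo-5-phenylpent-1-en-1-one (acylketene, formed in the flask) | O=C=CC(=O)CCc1ccccc1 | intermediate
14 | ethyl 2-methyl-4-oxo-6-(2-phenylethyl)-4H-pyran-3-carboxylate | CCOC(=O)c1c(C)oc(CCc2ccccc2)cc1=O | intermediate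
15 | ethyl 2-[(E)-2-(dimethylamino)ethenyl]-4-oxo-6-(2-phenylethyl)-4H-pyran-3-carboxylate (enamine, formed in the flask) | CCOC(=O)c1c(/C=C/N(C)C)oc(CCc2ccccc2)cc1=O | intermediate
16 | 2-(2-phenylethyl)-4H,5H-pyrano[4,3-b]pyran-4,5-dione | O=c1cc(CCc2ccccc2)oc2ccoc(=O)c12 | intermediate
17 | bridged lactone cycloadduct of 16 and 8: C4a and C7 joined by –C(=O)–O–, C8=C8a double bond, 5-aryloxy endo (anti to the lactone bridge), 6-acetoxy exo, 5,6-trans (formed in the flask) | O=C1C=C(CCc2ccccc2)OC2=C[C@@H]3OC(=O)[C@]12[C@H](Oc1cc2c(=O)cc(CCc4ccccc4)oc2cc1OCc1ccccc1)[C@H]3OC(C)=O | intermediate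
18 | (5S,6S)-5-{[7-(benzyloxy)-4-oxo-2-(2-phenylethyl)-4H-chromen-6-yl]oxy}-4-oxo-2-(2-phenylethyl)-5,6-dihydro-4H-chromen-6-yl acetate | O=c1cc(CCc2ccccc2)oc2c1[C@H](Oc1cc3c(=O)cc(CCc4ccccc4)oc3cc1OCc1ccccc1)[C@@H](OC(C)=O)C=C2 | intermediate
19 | (5S,6S)-5-{[7-(benzyloxy)-4-oxo-2-(2-phenylethyl)-4H-chromen-6-yl]oxy}-6-hydroxy-2-(2-phenylethyl)-5,6-dihydro-4H-chromen-4-one | O=c1cc(CCc2ccccc2)oc2c1[C@H](Oc1cc3c(=O)cc(CCc4ccccc4)oc3cc1OCc1ccccc1)[C@@H](O)C=C2 | intermediate
20 | (5S,6R,7R,8R)-5-{[7-(benzyloxy)-4-oxo-2-(2-phenylethyl)-4H-chromen-6-yl]oxy}-7,8-epoxy-6-hydroxy-2-(2-phenylethyl)-5,6,7,8-tetrahydro-4H-chromen-4-one | O=c1cc(CCc2ccccc2)oc2c1[C@H](Oc1cc3c(=O)cc(CCc4ccccc4)oc3cc1OCc1ccccc1)[C@@H](O)[C@H]1O[C@@H]21 | intermediate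
21 | (5S,6S,7R,8S)-5-{[7-(benzyloxy)-4-oxo-2-(2-phenylethyl)-4H-chromen-6-yl]oxy}-6,7,8-trihydroxy-2-(2-phenylethyl)-5,6,7,8-tetrahydro-4H-chromen-4-one | O=c1cc(CCc2ccccc2)oc2c1[C@H](Oc1cc3c(=O)cc(CCc4ccccc4)oc3cc1OCc1ccccc1)[C@@H](O)[C@@H](O)[C@@H]2O | intermediate
22 | (5S,6S,7R,8S)-6,7,8-trihydroxy-5-{[7-hydroxy-4-oxo-2-(2-phenylethyl)-4H-chromen-6-yl]oxy}-2-(2-phenylethyl)-5,6,7,8-tetrahydro-4H-chromen-4-one | O=c1cc(CCc2ccccc2)oc2c1[C@H](Oc1cc3c(=O)cc(CCc4ccccc4)oc3cc1O)[C@@H](O)[C@@H](O)[C@@H]2O | target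

**Step count**
Total steps: 12. Longest linear sequence: 9 (steps 1 to 4, then 8 to 12); the diene branch (steps 5 to 7) joins at step 8.

**Three steps most likely to fail**

1. Step 8. What may go wrong: incomplete face or endo/exo control (the two topicities give opposite enantiomers after CO2 loss), scrambling of the E geometry through a stepwise zwitterionic addition, or elimination of aryloxide or acetate to an aromatic chromone while CO2 is expelled. Fallback (control by resolution instead of by catalyst): from 16 and 8 the cycloaddition is run without any metal (toluene, 110 °C), so that 17 and its mirror image F1 form together and lose CO2 to give 18 mixed with the (5R,6R)-acetate F2. Methanolysis as in step 9 then gives 19 mixed with the (5R,6R)-dienol F3. A lipase (immobilised Candida antarctica lipase B, vinyl acetate, t-BuOMe, 30 °C) should acetylate F3 back to F2 faster than it acetylates 19, following the usual size rule for secondary alcohols (large aryloxy-bearing side against the small vinylic side). Unreacted 19 is separated from F2 and the route is rejoined at 19.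

2. Step 3. What may go wrong: slow transmetalation of the pinacol boronate, double coupling, or protodeboronation. Fallback (halide instead of boron chemistry): from 5, Ullmann-type vinylation with (E)-1,2-diiodoethene (3 equiv, CuI, N,N-dimethylglycine, Cs2CO3, dioxane, 80 °C) should give the (E)-2-aryloxyvinyl iodide F4 with retention. A second copper-catalysed C–O coupling with CsOAc (CuI, 1,10-phenanthroline, toluene, 90 °C) should then give 8, bypassing 7.

3. Step 11. What may go wrong: acid-induced ionisation of the C5 aryl ether (loss of the lower half or aromatisation) or competing attack of water at C7. Fallback (metal-templated delivery of a carboxylate instead of free acid): from 20, Ti(OiPr)4 (1.5 equiv) and PhCO2H in CH2Cl2 at rt should bind the C6 hydroxyl and deliver benzoate to the distal epoxide carbon C8 with inversion, giving the 8-benzoate F5. Methanolysis (K2CO3, MeOH, 0 °C) then gives 21.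

**Further compounds**
F1 | step 8 | mirror image of bridged lactone 17 | O=C1C=C(CCc2ccccc2)OC2=C[C@H]3OC(=O)[C@@]12[C@@H](Oc1cc2c(=O)cc(CCc4ccccc4)oc2cc1OCc1ccccc1)[C@@H]3OC(C)=O
F2 | step 8 | (5R,6R)-5-{[7-(benzyloxy)-4-oxo-2-(2-phenylethyl)-4H-chromen-6-yl]oxy}-4-oxo-2-(2-phenylethyl)-5,6-dihydro-4H-chromen-6-yl acetate | O=c1cc(CCc2ccccc2)oc2c1[C@@H](Oc1cc3c(=O)cc(CCc4ccccc4)oc3cc1OCc1ccccc1)[C@H](OC(C)=O)C=C2
F3 | step 8 | (5R,6R)-5-{[7-(benzyloxy)-4-oxo-2-(2-phenylethyl)-4H-chromen-6-yl]oxy}-6-hydroxy-2-(2-phenylethyl)-5,6-dihydro-4H-chromen-4-one | O=c1cc(CCc2ccccc2)oc2c1[C@@H](Oc1cc3c(=O)cc(CCc4ccccc4)oc3cc1OCc1ccccc1)[C@H](O)C=C2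
F4 | step 3 | 7-(benzyloxy)-6-{[(E)-2-iodoethenyl]oxy}-2-(2-phenylethyl)-4H-chromen-4-one | O=c1cc(CCc2ccccc2)oc2cc(OCc3ccccc3)c(O/C=C/I)cc12
F5 | step 11 | (5S,6S,7R,8S)-5-{[7-(benzyloxy)-4-oxo-2-(2-phenylethyl)-4H-chromen-6-yl]oxy}-6,7-dihydroxy-4-oxo-2-(2-phenylethyl)-5,6,7,8-tetrahydro-4H-chromen-8-yl benzoate | O=c1cc(CCc2ccccc2)oc2c1[C@H](Oc1cc3c(=O)cc(CCc4ccccc4)oc3cc1OCc1ccccc1)[C@@H](O)[C@@H](O)[C@@H]2OC(=O)c1ccccc1
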